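Monday's, Sunday's and Wednesday's runs stand behind cedar and elm, two flasks with the same charge and different reaction times.

| flask | free monomer | initiator | remark | time |
|---|---|---|---|---|
| Monday's | 1 M | 5 mol% | run made earlier |  |
| Sunday's | 2.2 M | 5 mol% | run made earlier |  |
| Wednesday's | 1.5 M | 10 mol% | run made earlier |  |
| cedar | 1.5 M | 5 mol% |  | 4.0 h |
| elm | 1.5 M | 5 mol% |  | 1.0 h |

| run | time / h | monomer in chains / % |
|---|---|---|
| Monday's | 0.833 | 3 |
| Monday's | 1.50 | 5 |
| Monday's | 2.50 | 3 |
| Monday's | 3.00 | 9 |
| Sunday's | 0.417 | 3 |
| Sunday's | 1.00 | 7 |
| Sunday's | 2.00 | 12 |
| Sunday's | 3.00 | 22 |
| Wednesday's | 0.250 | 0 |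
| Wednesday's | 0.667 | 1 |
| Wednesday's | 1.33 | 12 |
| Wednesday's | 3.00 | 27 |

(each reading ± 2 percentage points)

- the average divides the monomer in chains by the number of chains begun, living and dead together
- the earlier runs do not show the number of chains; that part of a forecast is a guess

1. which of the two ends with the longer chains by the average number of monomer units in a chain (chains begun, living or dead) ("neither" if they lie within 10 %) (cedar / elm / neither)
2. average number of monomer units in a chain (chains begun, living or dead) at the end, cedar
3. average number of monomer units in a chain (chains begun, living or dead) at the end, elm

Each last reading, divided by time, by c(free monomer) and by the initiator loading, gives 0.600 M⁻¹ h⁻¹ for Monday's run, 0.667 M⁻¹ h⁻¹ for Sunday's and 0.600 M⁻¹ h⁻¹ for Wednesday's, although Monday's 9 % carries a scatter of 2 percentage points. These values lie close, and all three readings stand at 3.00 h, so they speak for proportionality to c(free monomer) and to the loading but say nothing about time; uptake linear in time is an assumption here, with the mean as coefficient.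

The bench rule takes the statistical case as zero: every initiator charged has begun one chain, so the average length (number-average degree of polymerisation) is the fraction in chains divided by the loading. If an initiator begins at most one chain, this is a floor on the length. The loading then cancels, and the floor is the coefficient times c(free monomer) times time, which makes 0.622 M⁻¹ h⁻¹ the floor length gained per molar hour.

At the 1.5 M of both flasks, the floor reaches one unit at 1.07 h. On that assumed line, cedar's floor is 3.73. Elm's is 0.933, less than one unit, and a begun chain holds at least one unit, so the rule stops at this border: by this estimate, not all of elm's initiator has begun. Two lower bounds do not order the flasks, since the earlier runs do not show the number of chains. The reckoning here therefore gives an estimated floor of 3.73 for cedar and one unit for elm, and names cedar as the longer as a guess, with its estimated floor 4.00 times elm's reckoned one.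

The forecast also says cedar, but gives values rather than floors: 4 for cedar and 1.7 for elm, adding that “The chain count is unobserved”.

The flasks give 6.82 for cedar and 2.31 for elm, so the longer chains stand in cedar.

    free monomer + initiator → living end + monomer in chains (k = 0.00520 M⁻¹ min⁻¹)
    free monomer + living end → monomer in chains + living end, rate k2*[living end]*[free monomer] (k = 0.0270 M⁻¹ min⁻¹)
    free monomer + initiator → spent initiator (k = 0.00180 M⁻¹ min⁻¹)

At 1.00 h, elm still holds 54.0 % of its initiator, and its length is 2.48 times its floor; cedar's length is 1.83 times its floor, with 10.6 % left at 4.00 h. Cedar's charge read at 10 h has a floor of 9.33 and gives 14.6, which is 1.56 times that floor, with 1.13 % of its initiator left.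

The earlier runs and the new flask stem from a simulated flask with made-up constants.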